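The bicycle is read as a 2-acylmethylene tetrahydrofuran whose exocyclic carbon C7 and ring methylene C3a (benzofuran numbering), both flanking the enol-ether carbon C7a, are C-acylated by one dimethylmalonyl unit (C4–C5–C6). The key step therefore starts from an open-chain hydroxy ynone: its alkoxide closes the dihydrofuran by oxa-Michael addition (O1–C7a) and the resulting enolate is annulated with dimethylmalonyl dichloride (C6–C7, C3a–C4), so both rings form in one flask. Because O1 is the only free oxygen, the furan fusion is unambiguous. The precursor already carries both stereocentres, set from geraniol by Sharpless epoxidation and invertive epoxide hydrolysis, and holds the tertiary alcohol as a migration-resistant TBS ether.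

Key step: step 7

Remark on the chemistry: ring atoms are numbered as in 1-benzofuran; the trione is drawn as the exocyclic enol with its OH hydrogen-bonded to C6=O, taken as the equilibrium tautomer reached on acidification, so its geometry needs no separate control; N-methoxy-N-methylisobutyramide is taken as a purchasable reagent.

Step 1
Reactants: 1 geraniol
Product: 2 (2S,3S)-2,3-epoxygeraniol, [(2S,3S)-3-methyl-3-(4-methylpent-3-en-1-yl)oxiran-2-yl]methanol
Conditions: Ti(Oi-Pr)4 (cat.), L-(+)-DET (cat.), t-BuOOH, 4 Å MS, CH2Cl2, −20 °C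
Reagents that add atoms: tert-butyl hydroperoxide, CC(C)(C)OO
Why: Sharpless asymmetric epoxidation is hydroxyl-directed, so only the allylic 2,3-alkene reacts, and the L-(+)-tartrate catalyst delivers oxygen to the face that gives the (2S,3S) epoxide, which sets C2 directly and C3 for the later inversion.

Step 2
Reactants: 2 (2S,3S)-2,3-epoxygeraniol
Product: 3 (2S,3R)-3,7-dimethyloct-6-ene-1,2,3-triol
Conditions: HClO4 (cat.), THF/H2O, 0 °C → rt
Reagents that add atoms: water, O
Why: Acid-catalysed epoxide hydrolysis opens the protonated epoxide at the more substituted C3 in a borderline SN2 process with inversion while the C2–O bond stays intact, so the (2S,3R) triol should hold both stereocentres of the target, and the isolated trisubstituted alkene is inert to cold dilute acid.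

Step 3
Reactants: 3 (2S,3R)-3,7-dimethyloct-6-ene-1,2,3-triol
Product: 5 (2R)-6-methyl-2-[(2S)-oxiran-2-yl]hept-5-en-2-ol, via primary tosylate 4 (not isolated)
Conditions: TsCl, Et3N, Bu2SnO (cat.), CH2Cl2, 0 °C; then K2CO3, MeOH, 0 °C
Reagents that add atoms: p-toluenesulfonyl chloride, Cc1ccc(cc1)S(Cl)(=O)=O (tosyl group of intermediate 4 only; none of its atoms remain in 5)
Why: Tin-catalysed selective sulfonylation of the primary hydroxyl of a 1,2-diol followed by intramolecular Williamson (3-exo-tet) closure by the secondary alkoxide should give the terminal epoxide with retention at C2, because only the C1–O bond is broken, and the short cold carbonate treatment avoids Payne equilibration.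

Step 4
Reactants: 5 (2R)-6-methyl-2-[(2S)-oxiran-2-yl]hept-5-en-2-ol
Product: 6 tert-butyl(dimethyl){[(2R)-6-methyl-2-[(2S)-oxiran-2-yl]hept-5-en-2-yl]oxy}silane
Conditions: TBSOTf, 2,6-lutidine, CH2Cl2, −78 → −20 °C
Reagents that add atoms: tert-butyldimethylsilyl trifluoromethanesulfonate, CC(C)(C)[Si](C)(C)OS(=O)(=O)C(F)(F)F
Why: Silylation of a tertiary alcohol with a silyl triflate and a hindered pyridine base needs no alkoxide, so the neighbouring epoxide is neither opened nor Payne-rearranged, and the TBS group is chosen because it should not shift to a neighbouring alkoxide in steps 5–7.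

Step 5
Reactants: 6 tert-butyl(dimethyl){[(2R)-6-methyl-2-[(2S)-oxiran-2-yl]hept-5-en-2-yl]oxy}silane; 7 1-(trimethylsilyl)propyne
Product: 9 (5S,6R)-6-(tert-butyldimethylsilyloxy)-6,10-dimethylundec-9-en-1-yn-5-ol, via TMS-alkyne 8 (not isolated)
Conditions: 7, n-BuLi, THF, −78 → −20 °C; then 6, BF3·OEt2, −78 °C; then MeOH, K2CO3, rt
Reagents that add atoms: none
Why: BF3-assisted SN2 opening of a terminal epoxide by a propargylic organolithium (Yamaguchi-type conditions) occurs at the unhindered CH2, so the carbinol stereocentre is untouched, and methanolic carbonate then cleaves the alkynyl C–Si bond while the tertiary TBS ether survives.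

Step 6
Reactants: 9 (5S,6R)-6-(tert-butyldimethylsilyloxy)-6,10-dimethylundec-9-en-1-yn-5-ol; 10 N-methoxy-N-methylisobutyramide
Product: 11 (8S,9R)-9-(tert-butyldimethylsilyloxy)-8-hydroxy-2,9,13-trimethyltetradec-12-en-4-yn-3-one
Conditions: n-BuLi (2.1 equiv), THF, −78 °C; 10, −78 → 0 °C; inverse quench into cold 1 M HCl
Reagents that add atoms: none
Why: Weinreb ketone synthesis on the alkoxide/acetylide dianion stops at the chelated tetrahedral adduct, which prevents over-addition and keeps alkoxide and ynone apart, and the acidic inverse quench protonates the liberated N,O-dimethylhydroxylamine before it can add to the ynone.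

Step 7
Reactants: 11 (8S,9R)-9-(tert-butyldimethylsilyloxy)-8-hydroxy-2,9,13-trimethyltetradec-12-en-4-yn-3-one; 12 dimethylmalonyl dichloride
Product: 15 (2S)-2-[(2R)-2-(tert-butyldimethylsilyloxy)-6-methylhept-5-en-2-yl]-7-[(Z)-1-hydroxy-2-methylpropylidene]-5,5-dimethyl-2,3-dihydro-1-benzofuran-4,6(5H,7H)-dione, via lithium allenolate 13 (not isolated), via C7-acylated acid chloride 14 (not isolated)
Conditions: LiHMDS (1.05 equiv), THF, −78 → −20 °C; MgBr2·OEt2 (3 equiv); cannulate into 12 (1.1 equiv), −78 °C; then i-Pr2NEt (3 equiv), DMAP (cat.), −78 °C → rt; cold 1 M HCl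
Reagents that add atoms: lithium bis(trimethylsilyl)amide, [Li]N([Si](C)(C)C)[Si](C)(C)C (lithium of intermediate 13 only; all atoms of 15 come from 11 and 12)
Why: Proposed new method: LiHMDS forms the alkoxide of the only free hydroxyl of 11, which adds to the ynone β-carbon by a 5-exo-dig oxa-Michael closure (O1–C7a, dihydrofuran ring) to give allenolate 13; after proton relay from C3a and Li→Mg exchange this anion is a C7/C3a 1,3-dinucleophile, C7 attacks one acyl chloride of 12 to give 14, and amine/Mg soft enolisation of the now doubly activated C3a methylene closes the carbocycle by 6-(enolendo)-exo-trig acylation (C3a–C4), tautomerisation then giving the enolised trione. The closest known reaction types are the base-induced 5-exo-dig cyclisation of hydroxy ynones to 2-acylmethylene tetrahydrofurans, the Effenberger-type α,α′-bis-acylation of enol ethers by malonyl dichlorides and magnesium-mediated soft-enolisation C-acylation, none of which has been run as one cascade on a vinylogous ester enolate. No stereocentre is formed, and the carbinol C–O bond that becomes C2–O1 is never broken, so both existing centres pass through unchanged. The step needs C- over O-acylation, which is favoured by chelation of magnesium between the carbonyl oxygens, by DMAP returning any enol ester or enol lactone to the acylpyridinium stage, by the Thorpe–Ingold effect of the CMe2 group and by the irreversible formation of the strongly acidic trione enolate. Ring fusion is fixed by the substrate, because the tertiary oxygen is blocked by a silyl group too bulky to migrate and because acylation at C7 and C3a in either order leads to the same six-membered ring.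

Step 8
Reactants: 15 (2S)-2-[(2R)-2-(tert-butyldimethylsilyloxy)-6-methylhept-5-en-2-yl]-7-[(Z)-1-hydroxy-2-methylpropylidene]-5,5-dimethyl-2,3-dihydro-1-benzofuran-4,6(5H,7H)-dione
Product: 16 CNP0317212.1, (2S)-2-[(2R)-2-hydroxy-6-methylhept-5-en-2-yl]-7-[(Z)-1-hydroxy-2-methylpropylidene]-5,5-dimethyl-2,3-dihydro-1-benzofuran-4,6(5H,7H)-dione
Conditions: HF·pyridine, pyridine, THF, 0 °C → rt (48% aq. HF, MeCN if sluggish)
Reagents that add atoms: none
Why: Fluoride-driven Si–O cleavage with buffered HF·pyridine should remove the hindered tertiary TBS ether, and the enolised trione, the vinylogous ester and the trisubstituted alkene are inert to these mildly acidic conditions, so no stereocentre is touched.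

Compound list
1 | geraniol | CC(C)=CCC/C(C)=C/CO | starting material
2 | (2S,3S)-2,3-epoxygeraniol | CC(C)=CCC[C@]1(C)O[C@H]1CO | intermediate
3 | (2S,3R)-3,7-dimethyloct-6-ene-1,2,3-triol | CC(C)=CCC[C@@](C)(O)[C@@H](O)CO | intermediate
4 | (2S,3R)-2,3-dihydroxy-3,7-dimethyloct-6-en-1-yl 4-methylbenzenesulfonate (primary tosylate) | CC(C)=CCC[C@@](C)(O)[C@@H](O)COS(=O)(=O)c1ccc(C)cc1 | intermediate (not isolated)
5 | (2R)-6-methyl-2-[(2S)-oxiran-2-yl]hept-5-en-2-ol | CC(C)=CCC[C@@](C)(O)[C@@H]1CO1 | intermediate
6 | tert-butyl(dimethyl){[(2R)-6-methyl-2-[(2S)-oxiran-2-yl]hept-5-en-2-yl]oxy}silane | CC(C)=CCC[C@@](C)(O[Si](C)(C)C(C)(C)C)[C@@H]1CO1 | intermediate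
7 | 1-(trimethylsilyl)propyne | CC#C[Si](C)(C)C | starting material
8 | (5S,6R)-6-(tert-butyldimethylsilyloxy)-6,10-dimethyl-1-(trimethylsilyl)undec-9-en-1-yn-5-ol (TMS-alkyne) | CC(C)=CCC[C@@](C)(O[Si](C)(C)C(C)(C)C)[C@@H](O)CCC#C[Si](C)(C)C | intermediate (not isolated)
9 | (5S,6R)-6-(tert-butyldimethylsilyloxy)-6,10-dimethylundec-9-en-1-yn-5-ol | CC(C)=CCC[C@@](C)(O[Si](C)(C)C(C)(C)C)[C@@H](O)CCC#C | intermediate
10 | N-methoxy-N-methylisobutyramide (N-methoxy-N,2-dimethylpropanamide) | CC(C)C(=O)N(C)OC | starting material
11 | (8S,9R)-9-(tert-butyldimethylsilyloxy)-8-hydroxy-2,9,13-trimethyltetradec-12-en-4-yn-3-one (key-step precursor) | CC(C)=CCC[C@@](C)(O[Si](C)(C)C(C)(C)C)[C@@H](O)CCC#CC(=O)C(C)C | intermediate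
12 | 2,2-dimethylpropanedioyl dichloride (dimethylmalonyl dichloride) | CC(C)(C(=O)Cl)C(=O)Cl | starting material
13 | lithium 1-[(5S)-5-{(2R)-2-(tert-butyldimethylsilyloxy)-6-methylhept-5-en-2-yl}oxolan-2-ylidene]-3-methylbut-1-en-2-olate (allenolate; allene axis not controlled, both forms converge) | CC(C)=CCC[C@@](C)(O[Si](C)(C)C(C)(C)C)[C@@H]1CCC(=C=C(O[Li])C(C)C)O1 | intermediate (not isolated)
14 | 4-[(5S)-5-{(2R)-2-(tert-butyldimethylsilyloxy)-6-methylhept-5-en-2-yl}oxolan-2-ylidene]-2,2,6-trimethyl-3,5-dioxoheptanoyl chloride (push–pull alkene drawn in the rotamer that cyclises) | CC(C)=CCC[C@@](C)(O[Si](C)(C)C(C)(C)C)[C@@H]1CC/C(=C(/C(=O)C(C)C)C(=O)C(C)(C)C(Cl)=O)O1 | intermediate (not isolated)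
15 | (2S)-2-[(2R)-2-(tert-butyldimethylsilyloxy)-6-methylhept-5-en-2-yl]-7-[(Z)-1-hydroxy-2-methylpropylidene]-5,5-dimethyl-2,3-dihydro-1-benzofuran-4,6(5H,7H)-dione (key-step product) | CC(C)=CCC[C@@](C)(O[Si](C)(C)C(C)(C)C)[C@@H]1CC2=C(O1)/C(=C(/O)C(C)C)C(=O)C(C)(C)C2=O | intermediate
16 | CNP0317212.1, (2S)-2-[(2R)-2-hydroxy-6-methylhept-5-en-2-yl]-7-[(Z)-1-hydroxy-2-methylpropylidene]-5,5-dimethyl-2,3-dihydro-1-benzofuran-4,6(5H,7H)-dione | CC(C)=CCC[C@@](C)(O)[C@@H]1CC2=C(O1)/C(=C(/O)C(C)C)C(=O)C(C)(C)C2=O | target

Total step count: 8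
Longest linear sequence: 8 steps (1 → 16)

Steps most likely to fail

Step 7 (proposed new method). The enolate may be acylated on oxygen instead of carbon, giving an enol ester or a six-membered enol lactone, or two enolates may be acylated by one dichloride and oligomerise. The fallback uses known chemistry, sets out from 11 and comes back at 15. Compound 11 alone is cyclised with catalytic DBU in CH2Cl2 (base-catalysed 5-exo-dig oxa-Michael addition) and the product is isolated as (1E)-1-[(5S)-5-{(2R)-2-(tert-butyldimethylsilyloxy)-6-methylhept-5-en-2-yl}oxolan-2-ylidene]-3-methylbutan-2-one F1. F1 is deprotonated at C3a with LiHMDS and the dienolate is C-acylated with methyl 3-chloro-2,2-dimethyl-3-oxopropanoate to give the keto ester F2; a C7-acylated isomer, if formed, converges in the next operation. The carbocycle is then closed by a Dieckmann-type Claisen condensation of C7 onto the methyl ester (LiHMDS or t-BuOK, THF), which should give 15 after acidification.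

Step 2. Part of the opening may run through an SN1-like path with retention at C3, or water may attack C2; either would lower the stereochemical purity carried into the target. The fallback sets out from 1 and comes back at 5 without breaking any bond to C3. Geraniol 1 is epoxidised with the D-(−)-tartrate catalyst to (2R,3R)-2,3-epoxygeraniol F3. F3 is opened under Payne-rearrangement conditions with tert-butylthiol (aq. NaOH, t-BuOH, reflux), where the thiolate traps the transient terminal epoxide at C1 and gives (2R,3R)-1-(tert-butylsulfanyl)-3,7-dimethyloct-6-ene-2,3-diol F4. S-Methylation with Me3OBF4 gives the sulfonium tetrafluoroborate F5, and NaH in CH2Cl2 closes the epoxide by displacement of the sulfide to give 5 (C2 inverted once in the Payne step, C3 retained).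

Step 5. The Lewis acid may trigger semipinacol rearrangement of the α-silyloxy epoxide, the opening may be slow beside the fully substituted carbon, or the organolithium may react through its allenyl terminus. The fallback avoids the Lewis acid, sets out from 6 and comes back at 9. Epoxide 6 is opened with lithioacetonitrile (MeCN, n-BuLi, THF, −78 °C → rt) to (4S,5R)-5-(tert-butyldimethylsilyloxy)-4-hydroxy-5,9-dimethyldec-8-enenitrile F6. DIBAL-H reduction (CH2Cl2, −78 °C, Rochelle salt work-up) gives the lactol (5S)-5-[(2R)-2-(tert-butyldimethylsilyloxy)-6-methylhept-5-en-2-yl]oxolan-2-ol F7. Ohira–Bestmann homologation (dimethyl (1-diazo-2-oxopropyl)phosphonate, K2CO3, MeOH) converts the masked aldehyde into the terminal alkyne 9.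

Further compounds
F1 | step 7 | (1E)-1-[(5S)-5-{(2R)-2-(tert-butyldimethylsilyloxy)-6-methylhept-5-en-2-yl}oxolan-2-ylidene]-3-methylbutan-2-one | CC(C)=CCC[C@@](C)(O[Si](C)(C)C(C)(C)C)[C@@H]1CC/C(=C\C(=O)C(C)C)O1
F2 | step 7 | methyl 3-[(5S)-5-{(2R)-2-(tert-butyldimethylsilyloxy)-6-methylhept-5-en-2-yl}-2-(3-methyl-2-oxobutyl)-4,5-dihydrofuran-3-yl]-2,2-dimethyl-3-oxopropanoate | CC(C)=CCC[C@@](C)(O[Si](C)(C)C(C)(C)C)[C@@H]1CC(C(=O)C(C)(C)C(=O)OC)=C(CC(=O)C(C)C)O1
F3 | step 2 | (2R,3R)-2,3-epoxygeraniol | CC(C)=CCC[C@@]1(C)O[C@@H]1CO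
F4 | step 2 | (2R,3R)-1-(tert-butylsulfanyl)-3,7-dimethyloct-6-ene-2,3-diol | CC(C)=CCC[C@@](C)(O)[C@@H](O)CSC(C)(C)C
F5 | step 2 | tert-butyl[(2R,3R)-2,3-dihydroxy-3,7-dimethyloct-6-en-1-yl]methylsulfonium tetrafluoroborate (sulfur configuration not controlled) | CC(C)=CCC[C@@](C)(O)[C@@H](O)C[S+](C)C(C)(C)C.F[B-](F)(F)F
F6 | step 5 | (4S,5R)-5-(tert-butyldimethylsilyloxy)-4-hydroxy-5,9-dimethyldec-8-enenitrile | CC(C)=CCC[C@@](C)(O[Si](C)(C)C(C)(C)C)[C@@H](O)CCC#N
F7 | step 5 | (5S)-5-[(2R)-2-(tert-butyldimethylsilyloxy)-6-methylhept-5-en-2-yl]oxolan-2-ol (anomeric mixture) | CC(C)=CCC[C@@](C)(O[Si](C)(C)C(C)(C)C)[C@@H]1CCC(O)O1
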